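## Retrosynthetic overview

1. The target is an achiral tetramer A–CH2–B–CH2–B–CH2–A (ring A = propanoylfilicinic acid, ring B = propanoylphloroglucinol). Cutting the central B–CH2–B bridge gives two A–CH2–B dimers plus formaldehyde.
2. The A–CH2–B dimer is cut at its bridge into propanoylfilicinic acid (made electrophilic as its Mannich base) and propanoylphloroglucinol.
3. Propanoylfilicinic acid comes from propanoylphloroglucinol by dearomatising gem-C-dimethylation.
4. Propanoylphloroglucinol comes from cyclopentane-1,2,4-trione and 1-diazobutan-2-one (from propanoyl chloride) by a one-carbon ring expansion: a ring carbon shifts 1,2 onto the diazo carbon, then the ring aromatises. This step makes the six-membered ring and brings in the acyl chain.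
5. Ring order: one five-membered carbocycle is expanded to one benzenoid ring, and all four six-membered rings of the target are copies of it. Two copies are dearomatised to rings A; the bridges are closed A–B first and B–B last.

Assumption: the target has no stereocentre (each CMe2 carbon carries two identical methyl groups), so it is made as the single achiral compound drawn; cyclopentane-1,2,4-trione is taken as a purchasable catalogue compound.

## Route

Step 1
Reactants: 1 propanoyl chloride
Product: 3 1-diazobutan-2-one, via C-silyl diazoketone 2 (not isolated)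
Conditions: TMSCHN2 (2.0 M in hexanes, 2.2 equiv), THF/MeCN 1:1, 0 °C → rt, 12 h; aq. NaHCO3 work-up; kept as a CH2Cl2 solution
Reagents that add atoms: (trimethylsilyl)diazomethane, C[Si](C)(C)C=[N+]=[N-]
Why: The nucleophilic diazo carbon is C-acylated by the acid chloride (diazoketone-forming first stage of the Arndt–Eistert sequence, trimethylsilyldiazomethane variant); the second equivalent of the diazo reagent takes up HCl and the labile C–Si bond of 2 is hydrolysed on aqueous work-up.

Step 2
Reactants: 4 cyclopentane-1,2,4-trione; 3 1-diazobutan-2-one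
Product: 7 1-(2,4,6-trihydroxyphenyl)propan-1-one (propanoylphloroglucinol), via silyl enol ether 5 (not isolated), via aryl silyl ether 6 (not isolated)
Conditions: (Me3Si)2NH (0.55 equiv), CH2Cl2, 40 °C, 1 h, NH3 purged; then Sc(OTf)3 (10 mol %), 3 (1.1 equiv, slow addition), CH2Cl2, −20 °C → rt; then 1 M HCl/MeOH, rt
Reagents that add atoms: none
Why: Proposed new method: silylation fixes the acidic diosphenol as enol ether 5, so it cannot protonate the diazo compound, and leaves C1 as the only ketone that is not part of a vinylogous ester; Sc(OTf)3, held between the C1 carbonyl and the silyloxy oxygen, activates C1 for addition of the diazo carbon of 3, and in the resulting β-oxido diazonium ion the electron-rich enol-ether carbon C2 migrates to the diazo carbon in preference to the electron-poor α-keto CH2 (1,2-shift with loss of N2, formal acylcarbene insertion into the C1–C2 bond, five- to six-membered ring expansion), after which the 2-acylcyclohexane-1,3,5-trione enol ether tautomerises irreversibly to aromatic 6 and is desilylated to 7; the closest known reactions are the Lewis-acid-catalysed Tiffeneau–Demjanov-type (Büchner–Curtius–Schlotterbeck) homologation of cyclic ketones with α-diazo carbonyl compounds and the ring expansions of isatins and of ninhydrin with diazo compounds; no stereocentre arises.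

Step 3
Reactants: 7 1-(2,4,6-trihydroxyphenyl)propan-1-one
Product: 8 3,5-dihydroxy-6,6-dimethyl-2-propanoylcyclohexa-2,4-dien-1-one (propanoylfilicinic acid)
Conditions: NaOMe (3.0 equiv), MeI (2.1 equiv), MeOH, 0 °C → rt, 16 h; then 1 M HCl; NaHCO3 extraction, crystallisation
Reagents that add atoms: iodomethane, CI
Why: Dearomatising C-alkylation of the polyphenoxide (the classical gem-dimethylation of acylphloroglucinols to acylfilicinic acids): two C-methylations at the same ring carbon give the non-aromatisable 6,6-dimethyl trione, which is far more acidic than the mono- and 3,5-dimethylated phenolic by-products and is separated from them by bicarbonate extraction; the quaternary carbon bears two identical methyl groups and is not a stereocentre.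

Step 4
Reactants: 8 3,5-dihydroxy-6,6-dimethyl-2-propanoylcyclohexa-2,4-dien-1-one; 7 1-(2,4,6-trihydroxyphenyl)propan-1-one (3 equiv, excess recovered)
Product: 11 1-{3-[(2,6-dihydroxy-3,3-dimethyl-4-oxo-5-propanoylcyclohexa-1,5-dien-1-yl)methyl]-2,4,6-trihydroxyphenyl}propan-1-one (A–CH2–B dimer), via Mannich base 9 (not isolated), via methylene trione 10 (not isolated)
Conditions: 8 added to Me2N=CH2 I (1.05 equiv), MeCN, 0 °C → rt, 1 h; then 7 (3 equiv), NaOAc (1.1 equiv), 70 °C, 6 h
Reagents that add atoms: N,N-dimethylmethylideneammonium iodide (Eschenmoser's salt), C=[N+](C)C.[I-]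
Why: Mannich reaction at the only C–H carbon of 8 gives 9, which on warming loses dimethylamine (E1cB) to the exo-methylene trione 10, and this acceptor is captured by a nucleophilic ring carbon of 7 (Friedel–Crafts-type Michael addition to a quinone-methide-like enone); forming 9 before 7 is added suppresses the A–CH2–A homodimer and the threefold excess of 7 suppresses double alkylation.

Step 5
Reactants: 11 A–CH2–B dimer (2 equiv)
Product: 12 di{3-[(2,6-dihydroxy-3,3-dimethyl-4-oxo-5-propanoylcyclohexa-1,5-dien-1-yl)methyl]-2,4,6-trihydroxy-5-propanoylphenyl}methane (CNP0541376.0)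
Conditions: 37 % aq. CH2O (0.55 equiv per 11), 1 % aq. NaOH, 0 °C → rt, 20 min; then 1 M HCl
Reagents that add atoms: formaldehyde, C=O
Why: Phenol–formaldehyde condensation (hydroxymethylation of the single remaining aromatic C–H of 11, dehydration to the ortho-quinone methide and Michael capture by a second molecule of 11), the classical way from norflavaspidic-type dimers to their methylene-bis tetramers; because 11 has only one nucleophilic C–H the reaction stops at 12, and short contact with cold dilute alkali limits methylene exchange.

## Compound list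

1 | propanoyl chloride | CCC(Cl)=O | starting material
2 | 1-diazo-1-(trimethylsilyl)butan-2-one | CCC(=O)C(=[N+]=[N-])[Si](C)(C)C | intermediate
3 | 1-diazobutan-2-one | CCC(=O)C=[N+]=[N-] | intermediate
4 | cyclopentane-1,2,4-trione | O=C1CC(=O)C(=O)C1 | starting material
5 | 2-(trimethylsilyloxy)cyclopent-2-ene-1,4-dione | C[Si](C)(C)OC1=CC(=O)CC1=O | intermediate
6 | 1-[2,4-dihydroxy-6-(trimethylsilyloxy)phenyl]propan-1-one | CCC(=O)c1c(O)cc(O)cc1O[Si](C)(C)C | intermediate
7 | 1-(2,4,6-trihydroxyphenyl)propan-1-one (propanoylphloroglucinol) | CCC(=O)c1c(O)cc(O)cc1O | intermediate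
8 | 3,5-dihydroxy-6,6-dimethyl-2-propanoylcyclohexa-2,4-dien-1-one (propanoylfilicinic acid) | CCC(=O)C1=C(O)C=C(O)C(C)(C)C1=O | intermediate
9 | 4-[(dimethylamino)methyl]-3,5-dihydroxy-6,6-dimethyl-2-propanoylcyclohexa-2,4-dien-1-one | CCC(=O)C1=C(O)C(CN(C)C)=C(O)C(C)(C)C1=O | intermediate
10 | 5-hydroxy-2,2-dimethyl-6-methylidene-4-propanoylcyclohex-4-ene-1,3-dione | CCC(=O)C1=C(O)C(=C)C(=O)C(C)(C)C1=O | intermediate
11 | 1-{3-[(2,6-dihydroxy-3,3-dimethyl-4-oxo-5-propanoylcyclohexa-1,5-dien-1-yl)methyl]-2,4,6-trihydroxyphenyl}propan-1-one | CCC(=O)C1=C(O)C(Cc2c(O)cc(O)c(C(=O)CC)c2O)=C(O)C(C)(C)C1=O | intermediate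
12 | di{3-[(2,6-dihydroxy-3,3-dimethyl-4-oxo-5-propanoylcyclohexa-1,5-dien-1-yl)methyl]-2,4,6-trihydroxy-5-propanoylphenyl}methane (CNP0541376.0, achiral) | CCC(=O)C1=C(O)C(Cc2c(O)c(Cc3c(O)c(CC4=C(O)C(C)(C)C(=O)C(C(=O)CC)=C4O)c(O)c(C(=O)CC)c3O)c(O)c(C(=O)CC)c2O)=C(O)C(C)(C)C1=O | target

## Step count and risks

Total steps: 5. Longest linear sequence: 5 (1 → 3 → 7 → 8 → 11 → 12).

**Step 2 (the proposed ring expansion).** It can fail in three ways: the α-keto CH2 migrates instead of C2 and gives the 2,3,5-trioxygenated isomer, the diazoketone O-alkylates the substrate, or a spiro-epoxide forms. The fallback uses only known chemistry, sets out from 1 and comes back at 7. Resorcinol F1 is silylated (TBSCl, imidazole, DMF) to 1,3-bis(tert-butyldimethylsilyloxy)benzene F2. Sterically controlled meta C–H borylation ([Ir(OMe)(cod)]2, 4,4'-di-tert-butyl-2,2'-bipyridine, B2pin2, hexane, 60 °C) gives 2-[3,5-bis(tert-butyldimethylsilyloxy)phenyl]-4,4,5,5-tetramethyl-1,3,2-dioxaborolane F3. Oxidation with H2O2/NaOH followed by HCl/MeOH removes boron and both silyl groups to give phloroglucinol F4. Friedel–Crafts acylation of F4 with 1 (AlCl3, CH2Cl2/MeNO2, 0 °C → 40 °C) gives 7.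

**Step 4 (cross-bridging).** The risk is statistical over-reaction to the A–CH2–B–CH2–A trimer or to the A–CH2–A homodimer. The fallback reverses the polarity, sets out from 7 and 8 and comes back at 11. Compound 7 (2 equiv) is aminomethylated with Me2N=CH2 I (1 equiv, MeCN, 0 °C, NaHCO3 work-up) to the mono-Mannich base 1-{3-[(dimethylamino)methyl]-2,4,6-trihydroxyphenyl}propan-1-one F5, which is isolated. F5 is heated with 8 in dioxane at 100 °C; thermal loss of dimethylamine gives the ortho-quinone methide of ring B, which is captured by the single nucleophilic carbon of 8 to give 11. Ring A cannot be alkylated twice.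

**Step 5 (final dimerisation).** The risk is alkali-induced methylene exchange (rottlerone-type scrambling of the A–CH2–B bridge) or incomplete coupling. The fallback changes the order of bridge formation, sets out from 7 (with 8) and comes back at 12. Compound 7 (4 equiv) is condensed with aq. CH2O (1 equiv, EtOH, cat. HCl, rt) to bis(2,4,6-trihydroxy-3-propanoylphenyl)methane F6, and excess 7 is recovered. F6 is then alkylated at its two remaining aromatic C–H positions with Mannich base 9 (2.2 equiv, generated from 8 and Me2N=CH2 I as in step 4; NaOAc, MeCN, 70 °C). This gives 12 directly under non-alkaline conditions.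

## Further compounds

F1 | step 2 | resorcinol | Oc1cccc(O)c1
F2 | step 2 | 1,3-bis(tert-butyldimethylsilyloxy)benzene | CC(C)(C)[Si](C)(C)Oc1cccc(O[Si](C)(C)C(C)(C)C)c1
F3 | step 2 | 2-[3,5-bis(tert-butyldimethylsilyloxy)phenyl]-4,4,5,5-tetramethyl-1,3,2-dioxaborolane | CC(C)(C)[Si](C)(C)Oc1cc(O[Si](C)(C)C(C)(C)C)cc(B2OC(C)(C)C(C)(C)O2)c1
F4 | step 2 | phloroglucinol (benzene-1,3,5-triol) | Oc1cc(O)cc(O)c1
F5 | step 4 | 1-{3-[(dimethylamino)methyl]-2,4,6-trihydroxyphenyl}propan-1-one | CCC(=O)c1c(O)cc(O)c(CN(C)C)c1O
F6 | step 5 | bis(2,4,6-trihydroxy-3-propanoylphenyl)methane | CCC(=O)c1c(O)cc(O)c(Cc2c(O)cc(O)c(C(=O)CC)c2O)c1O
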